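# Proposed synthesis of quercetin 3,3',7-trisulfate from 1,3,5-trifluorobenzene

## The problem

The target is a flavonol, a 2-aryl-3-oxychromen-4-one in which ring A (C4a to C8a) is fused to the pyranone ring C and ring B sits on C2; it has no stereocentre, so the task is one of connectivity and of telling five oxygen functions apart. O3, O7 and O3' carry sulfate monoesters, whereas O5 and O4' must end as free hydroxyls. Aryl sulfate monoesters are strongly acidic, polyanionic, labile to acid and heat, and incompatible with silica chromatography and organometallic steps, so they have to be introduced at the very end, with at most one neutral operation after them. O5 is held in a hydrogen bond to the C4 carbonyl and is the least reactive hydroxyl of a flavonol. O4' has no such protection and is the most acidic phenol of ring B, so it needs a group that survives acid and base and leaves under neutral conditions. The three oxygens to be sulfated should be unmasked together, by a method orthogonal to the O4' group. The key step rests on the ring A oxygens at C8a, C5 and C7: they are mutually meta around C4a, which is the pattern of 1,3,5-trifluorobenzene (4). Once the C4 carbonyl is attached at C4a, every C–F bond is ortho or para to it, so one fluoride can be displaced by an enolate oxygen to close ring C and the other two later by alkoxide.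

## Retrosynthesis

**17 to 16.** The last bond cut is the benzyl C–O bond at O4'. Hydrogenolysis is neutral and leaves aryl sulfates alone. A free 4'-hydroxyl during sulfation would itself be sulfated, so this oxygen must stay masked until the end. Precursor 16 differs from the target 17 only by the benzyl group. The forward step must cleave O–CH2Ph without reducing C2=C3 or hydrolysing a sulfate.

**16 to 15.** The three S–O bonds are cut together, leading to 4'-O-benzylquercetin (15). This compound has four free hydroxyls, but the chelated 5-OH should be the last to react, so no separate protecting group for O5 is planned; that saves two steps against a route with an orthogonal group there. The forward reaction must drive sulfation to completion at O3, O7 and O3' and stop before O5.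

**15 to 14 to 13 and 1.** All four oxygens to be freed in 15 carry the same 4-methoxybenzyl (PMB) group in 14, so one acidolysis releases them while the plain benzyl ether stays. The C5–O and C7–O bonds of 14 are then cut back to C–F bonds in the difluoroflavone 13, with two equivalents of 4-methoxybenzyl alcohol (1) as the oxygen source, one for each fluoride. Both positions receive the same nucleophile, so no regiochemical question arises. The forward reaction is a double nucleophilic aromatic substitution; the second fluoride must still be reactive after the first has been replaced by a donor.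

**13 to 6 and 11 (through 12).** This is the strategic cut: O1–C8a and C2–C3. The classical closure at O1–C2 would need a phloroglucinol ketone with one free and two protected hydroxyls. Here fluorine serves as leaving group at C8a and as latent oxygen at C5 and C7, and the two ortho fluorides are equivalent. The precursors are two simple benzene derivatives, the α-PMB-oxy ketone 6 and the aroyl chloride 11, joined through the diketone 12. The forward reaction needs C-acylation of the ketone over O-acylation and displacement of an ortho fluoride by the diketonate oxygen.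

**6 to 3 and 4 (through 5); 3 to 1 and 2.** The C4–C4a bond is cut. Friedel–Crafts acylation of a trifluoroarene is unattractive, but each C–H of 4 lies between two fluorines and is acidic enough for lithiation to 5. The acyl partner is the N-methoxy-N-methylamide 3, which stops cleanly at the ketone. Amide 3 comes from 1 and the commercial chloroacetamide 2 by one C–O bond formation, so O3 of the target is present from the first step.

**11 to 10, 9, 8 and 7.** Ring B needs only functional group changes on methyl 3,4-dihydroxybenzoate (7). The more acidic 4-hydroxyl is benzylated first (8), the 3-hydroxyl then takes the PMB group (9), and saponification (10) and neutral chlorination give 11. The forward sequence asks only for regioselective mono-benzylation and an acid chloride formation that spares the PMB ether.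

## Roads not taken

**Alternative 1: carbonylative α-arylation with carbon monoxide as C2.** The cut is at C2–C1' and C2–C3, with carbon monoxide A4 supplying C2, and at O1–C2. In the forward direction the tetra-MOM ketone A2, the aryl bromide A3 and A4 would couple under Pd(OAc)2 with 1,3-bis(diphenylphosphino)propane and base. An HCl/methanol quench would remove the MOM groups and close ring C to give the 4'-O-benzylquercetin A1.

- Merits: A1 is the same compound as 15 of the chosen route. It would arrive in one operation from two fragments, with ring A oxygens taken from phloroglucinol chemistry and no fluoride displacement. On step count this road is shorter by about three steps and is the better one in that respect.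
- Weak points: carbonylative α-arylation is established for simple alkyl aryl ketones. A2 is α-oxygenated and its carbonyl is flanked by two ortho alkoxy groups. The electron-rich bromide A3 adds slowly to zerovalent palladium. Direct arylation without insertion of A4 would give a deoxybenzoin, and the acidic diketone product can sequester base and metal. A2 also needs four MOM groups, one of them on a chelated ortho hydroxyl.
- Comparison: the chosen plan sets two individually well-understood events (C-acylation of a ketone by an acid chloride, intramolecular fluoride displacement) against this shorter but less certain three-component step.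

**Alternative 2: carbonylative alkyne annulation with carbon monoxide as C4.** The cut is at C4a–C4, C3–C4 and O1–C2. The iodophenol A5, A4 and the arylacetylene A6 would react under PdCl2(PPh3)2 and diethylamine to give the flavone A7.

- Merits: three bonds and ring C form in one mild, well-precedented step. As a ring construction it is at least as reliable as the acylation and ring closure chosen here.
- Weak points: A7 has hydrogen at C3, and the target needs a sulfate there. A separate C3 oxidation of an electron-rich flavone with acid-labile MOM groups would have to follow, a transformation of modest reliability. Five-membered closure to an aurone competes with the six-membered mode. A5 requires mono-iodination and partial protection of phloroglucinol, and A6 costs a homologation of the ring B aldehyde.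
- Comparison: the chosen plan carries O3 from the first step inside the α-alkoxy ketone, so no C–H oxidation is needed, and this outweighs the more elegant ring formation.

**Alternative 3: thermal Mentzer annulation of unprotected phloroglucinol.** The cut is at C4–C4a and O1–C2. The triol A8 (phloroglucinol) and the α-pivaloyloxy aroylacetate A9 would be heated at about 240 °C in a high-boiling ether to give the 3,3'-di-O-pivaloyl-4'-O-benzylquercetin A10.

- Merits: ring A comes from A8, the cheapest possible building block, which is symmetric and needs no protection. The 5- and 7-hydroxyls emerge free, and removal of the pivalates from A10 would again lead to 15. On paper this is the shortest road.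
- Weak points: at this temperature pivaloyl groups can migrate to the hydroxyls of A8 or to O7 of the product. The coumarin mode of condensation (attack at the ketone carbonyl) competes. The α-acyloxy β-ketoester and the benzyl ether are under thermal stress, and A9 needs an α-oxygenation of an aroylacetate.
- Comparison: the chosen plan never exceeds about 60 °C, and each bond forms in a step whose selectivity is set by structure (chelation, a six-membered transition state). It pays for this with more steps and with the later introduction of O5 and O7.

Key step: step 7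

Assumption: sulfate monoesters are written as hydrogen sulfates, as in the target formula; they would be handled as ammonium or potassium salts, and the acid form is reached by cation exchange.

## Route

Step 1
Reactants: 1 4-methoxybenzyl alcohol; 2 2-chloro-N-methoxy-N-methylacetamide
Product: 3 N-methoxy-2-[(4-methoxybenzyl)oxy]-N-methylacetamide
Conditions: NaH, n-Bu4NI (cat.), THF, 0 °C to rt
Reagents that add atoms: none
Why: Williamson etherification; the sodium alkoxide of 1 displaces the activated α-chloride by SN2, and the N-methoxy-N-methylamide is not attacked by alkoxide under these conditions.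

Step 2
Reactants: 4 1,3,5-trifluorobenzene; 3 N-methoxy-2-[(4-methoxybenzyl)oxy]-N-methylacetamide
Product: 6 2-[(4-methoxybenzyl)oxy]-1-(2,4,6-trifluorophenyl)ethan-1-one, via (2,4,6-trifluorophenyl)lithium 5 (not isolated)
Conditions: n-BuLi, THF, −78 °C; then 3, −78 °C; then aq. NH4Cl
Reagents that add atoms: none
Why: Ortho-lithiation of the C–H flanked by two fluorines, then ketone synthesis from an N-methoxy-N-methylamide; the chelated tetrahedral adduct prevents over-addition and keeps the fluoride-activating ketone masked until the quench, and the low temperature prevents loss of LiF to an aryne.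

Step 3
Reactants: 7 methyl 3,4-dihydroxybenzoate
Product: 8 methyl 4-(benzyloxy)-3-hydroxybenzoate
Conditions: BnBr (1 equiv), K2CO3 (1 equiv), DMF, rt
Reagents that add atoms: benzyl bromide, BrCc1ccccc1
Why: Regioselective Williamson etherification; the 4-hydroxyl para to the ester is the more acidic, so one equivalent of weak base should form mainly the 4-phenoxide, and the minor 3-ether and bis-ether are removed by crystallisation or chromatography.

Step 4
Reactants: 8 methyl 4-(benzyloxy)-3-hydroxybenzoate
Product: 9 methyl 4-(benzyloxy)-3-[(4-methoxybenzyl)oxy]benzoate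
Conditions: PMBCl, K2CO3, n-Bu4NI (cat.), DMF, 50 °C
Reagents that add atoms: 4-methoxybenzyl chloride, COc1ccc(CCl)cc1
Why: Williamson etherification of the remaining phenol; no selectivity question is left.

Step 5
Reactants: 9 methyl 4-(benzyloxy)-3-[(4-methoxybenzyl)oxy]benzoate
Product: 10 4-(benzyloxy)-3-[(4-methoxybenzyl)oxy]benzoic acid
Conditions: LiOH, THF/MeOH/H2O, 40 °C; then 1 M HCl to pH 3–4, 0 °C
Reagents that add atoms: lithium hydroxide, [Li+].[OH-]
Why: Ester saponification; both benzylic ethers are stable to hydroxide, and brief cold acidification to pH 3–4 should spare the PMB ether.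

Step 6
Reactants: 10 4-(benzyloxy)-3-[(4-methoxybenzyl)oxy]benzoic acid
Product: 11 4-(benzyloxy)-3-[(4-methoxybenzyl)oxy]benzoyl chloride
Conditions: 1-chloro-N,N,2-trimethylprop-1-en-1-amine, CH2Cl2, 0 °C to rt; used crude
Reagents that add atoms: 1-chloro-N,N,2-trimethylprop-1-en-1-amine, CC(C)=C(Cl)N(C)C
Why: Acid chloride formation with an α-chloroenamine under neutral conditions; the acid adds to the keteniminium form and chloride displaces the amide, so no HCl is set free to attack the PMB ether.

Step 7
Reactants: 6 2-[(4-methoxybenzyl)oxy]-1-(2,4,6-trifluorophenyl)ethan-1-one; 11 4-(benzyloxy)-3-[(4-methoxybenzyl)oxy]benzoyl chloride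
Product: 13 2-{4-(benzyloxy)-3-[(4-methoxybenzyl)oxy]phenyl}-5,7-difluoro-3-[(4-methoxybenzyl)oxy]-4H-chromen-4-one, via acyclic 2-alkoxy-1,3-diketone 12 (not isolated)
Conditions: MgBr2·OEt2, i-Pr2NEt, CH2Cl2, 0 °C to rt; dilute citric acid wash, solvent exchange; K2CO3, DMF, 60 °C
Reagents that add atoms: none
Why: MgBr2 chelates the carbonyl and α-ether oxygens of 6, so the hindered amine can deprotonate C3 (soft enolisation) and the chelated enolate is acylated at carbon by 11, forming C2–C3; the product 12 is held as its magnesium diketonate, which prevents a second acylation. After removal of magnesium, K2CO3 in DMF regenerates the diketonate, whose oxygen on the ring B carbonyl adds to C8a of the trifluorophenyl ring to give a σ-adduct stabilised by the C4 carbonyl, and loss of fluoride forms O1–C8a (intramolecular SNAr by addition–elimination). The closest known reaction type is the flavone synthesis from 2-fluoroaryl ketones by Claisen-type C-acylation and SNAr closure of the diketone, joined here to the MgBr2/amine acylation of ketones by acid chlorides. Ring C closes as a six-membered ring by attack of oxygen on an sp2 carbon, 6-exo-trig when counted across C8a=C8 and equally a 6-endo-trig conjugate addition across C4a=C8a, both allowed; attack through C3 would need a four-membered ring and is excluded. No stereocentre is formed, since the stereogenic C3 of 12 becomes planar. The step needs C- over O-acylation, which the chelated magnesium enolate secures, and displacement of an ortho over the para fluoride, which the intramolecular six-membered transition state secures; the two ortho fluorides are equivalent, so a single chromone should result. The fluorides left at C5 and C7 stay ortho and para to the C4 carbonyl and should not be attacked by carbonate at this temperature.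

Step 8
Reactants: 13 2-{4-(benzyloxy)-3-[(4-methoxybenzyl)oxy]phenyl}-5,7-difluoro-3-[(4-methoxybenzyl)oxy]-4H-chromen-4-one; 1 4-methoxybenzyl alcohol
Product: 14 2-{4-(benzyloxy)-3-[(4-methoxybenzyl)oxy]phenyl}-3,5,7-tris[(4-methoxybenzyl)oxy]-4H-chromen-4-one
Conditions: 1 (3 equiv in all), NaH (3 equiv), THF/DMF, 0 °C to 50 °C
Reagents that add atoms: 4-methoxybenzyl alcohol (the second equivalent of 1, one equivalent being consumed per fluoride), COc1ccc(CO)cc1
Why: Twofold nucleophilic aromatic substitution by sodium 4-methoxybenzyl oxide, in which two equivalents of the alkoxide are consumed, one at C7 and one at C5. C7–F is para and C5–F ortho to the chromone carbonyl, fluoride is the best leaving group in addition–elimination, and warming with excess alkoxide should carry the slower second substitution.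

Step 9
Reactants: 14 2-{4-(benzyloxy)-3-[(4-methoxybenzyl)oxy]phenyl}-3,5,7-tris[(4-methoxybenzyl)oxy]-4H-chromen-4-one
Product: 15 2-[4-(benzyloxy)-3-hydroxyphenyl]-3,5,7-trihydroxy-4H-chromen-4-one (4'-O-benzylquercetin)
Conditions: TFA, anisole (excess), CH2Cl2, 0 °C to rt
Reagents that add atoms: none
Why: Acidolysis of the four PMB ethers through the stabilised 4-methoxybenzyl cation, which anisole traps by Friedel–Crafts alkylation before it can attack ring A; the unsubstituted benzyl ether ionises far more slowly and should remain.

Step 10
Reactants: 15 2-[4-(benzyloxy)-3-hydroxyphenyl]-3,5,7-trihydroxy-4H-chromen-4-one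
Product: 16 4'-O-benzylquercetin 3,3',7-tris(hydrogen sulfate)
Conditions: SO3·NMe3 (excess), Et3N, DMF, 60 °C; size-exclusion or reversed-phase purification of the salt
Reagents that add atoms: sulfur trioxide–trimethylamine complex, C[N+](C)(C)S(=O)(=O)[O-]
Why: O-sulfonation of phenolic and enolic hydroxyls by a sulfur trioxide–amine complex; the 5-hydroxyl is tied in a hydrogen bond to the C4 carbonyl and is the least nucleophilic, so sulfation should stop at O3, O7 and O3'.

Step 11
Reactants: 16 4'-O-benzylquercetin 3,3',7-tris(hydrogen sulfate)
Product: 17 quercetin 3,3',7-tris(hydrogen sulfate) (quercetin 3,3',7-trisulfate)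
Conditions: H2 (1 atm), Pd/C, MeOH/H2O, rt; cation exchange (H+ form) for the free acid
Reagents that add atoms: none
Why: Hydrogenolysis of the benzyl aryl ether under neutral conditions; aryl sulfate salts are inert to H2 over palladium, and the tetrasubstituted C2=C3 bond of a flavonol is not reduced at ambient pressure.

## Compound list

1 | 4-methoxybenzyl alcohol | COc1ccc(CO)cc1 | starting material
2 | 2-chloro-N-methoxy-N-methylacetamide | CON(C)C(=O)CCl | starting material
3 | N-methoxy-2-[(4-methoxybenzyl)oxy]-N-methylacetamide | CON(C)C(=O)COCc1ccc(OC)cc1 | intermediate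
4 | 1,3,5-trifluorobenzene | Fc1cc(F)cc(F)c1 | starting material
5 | (2,4,6-trifluorophenyl)lithium | [Li]c1c(F)cc(F)cc1F | intermediate
6 | 2-[(4-methoxybenzyl)oxy]-1-(2,4,6-trifluorophenyl)ethan-1-one | O=C(COCc1ccc(OC)cc1)c1c(F)cc(F)cc1F | intermediate
7 | methyl 3,4-dihydroxybenzoate | COC(=O)c1ccc(O)c(O)c1 | starting material
8 | methyl 4-(benzyloxy)-3-hydroxybenzoate | COC(=O)c1ccc(OCc2ccccc2)c(O)c1 | intermediate
9 | methyl 4-(benzyloxy)-3-[(4-methoxybenzyl)oxy]benzoate | COC(=O)c1ccc(OCc2ccccc2)c(OCc2ccc(OC)cc2)c1 | intermediate
10 | 4-(benzyloxy)-3-[(4-methoxybenzyl)oxy]benzoic acid | O=C(O)c1ccc(OCc2ccccc2)c(OCc2ccc(OC)cc2)c1 | intermediate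
11 | 4-(benzyloxy)-3-[(4-methoxybenzyl)oxy]benzoyl chloride | O=C(Cl)c1ccc(OCc2ccccc2)c(OCc2ccc(OC)cc2)c1 | intermediate
12 | 1-{4-(benzyloxy)-3-[(4-methoxybenzyl)oxy]phenyl}-2-[(4-methoxybenzyl)oxy]-3-(2,4,6-trifluorophenyl)propane-1,3-dione (racemic, largely enolised) | O=C(c1ccc(OCc2ccccc2)c(OCc2ccc(OC)cc2)c1)C(OCc1ccc(OC)cc1)C(=O)c1c(F)cc(F)cc1F | intermediate
13 | 2-{4-(benzyloxy)-3-[(4-methoxybenzyl)oxy]phenyl}-5,7-difluoro-3-[(4-methoxybenzyl)oxy]-4H-chromen-4-one | O=c1c(OCc2ccc(OC)cc2)c(-c2ccc(OCc3ccccc3)c(OCc3ccc(OC)cc3)c2)oc2cc(F)cc(F)c12 | intermediate
14 | 2-{4-(benzyloxy)-3-[(4-methoxybenzyl)oxy]phenyl}-3,5,7-tris[(4-methoxybenzyl)oxy]-4H-chromen-4-one | O=c1c(OCc2ccc(OC)cc2)c(-c2ccc(OCc3ccccc3)c(OCc3ccc(OC)cc3)c2)oc2cc(OCc3ccc(OC)cc3)cc(OCc3ccc(OC)cc3)c12 | intermediate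
15 | 2-[4-(benzyloxy)-3-hydroxyphenyl]-3,5,7-trihydroxy-4H-chromen-4-one (4'-O-benzylquercetin) | O=c1c(O)c(-c2ccc(OCc3ccccc3)c(O)c2)oc2cc(O)cc(O)c12 | intermediate
16 | 4'-O-benzylquercetin 3,3',7-tris(hydrogen sulfate) | O=c1c(OS(=O)(=O)O)c(-c2ccc(OCc3ccccc3)c(OS(=O)(=O)O)c2)oc2cc(OS(=O)(=O)O)cc(O)c12 | intermediate
17 | quercetin 3,3',7-tris(hydrogen sulfate) | O=c1c(OS(=O)(=O)O)c(-c2ccc(O)c(OS(=O)(=O)O)c2)oc2cc(OS(=O)(=O)O)cc(O)c12 | target

## Step count and risks

Total step count: 11. Longest linear sequence: 9 steps (steps 3 to 11, from 7); the ring A branch (steps 1 and 2) joins at step 7.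

**Step 7 (key step).**
- What may go wrong: acylation of the magnesium enolate at oxygen instead of carbon; partial loss of a PMB ether to the Lewis acid; base-induced cleavage of the diketone at the very electrophilic trifluorobenzoyl carbonyl before ring closure.
- Fallback: this replaces the acylation by an aldol addition and oxidation, in which the electrophile can react only at carbon. It sets out from 9 and 6. Ester 9 is reduced with LiAlH4 in THF to {4-(benzyloxy)-3-[(4-methoxybenzyl)oxy]phenyl}methanol F1, which MnO2 in CH2Cl2 oxidises to 4-(benzyloxy)-3-[(4-methoxybenzyl)oxy]benzaldehyde F2. The lithium enolate of 6 (LiN(SiMe3)2, THF, −78 °C) adds to F2 to give the β-hydroxy ketone 3-{4-(benzyloxy)-3-[(4-methoxybenzyl)oxy]phenyl}-3-hydroxy-2-[(4-methoxybenzyl)oxy]-1-(2,4,6-trifluorophenyl)propan-1-one F3 as a mixture of diastereomers. Oxidation of both with Dess–Martin periodinane gives diketone 12, where the fallback rejoins the route for the K2CO3/DMF closure to 13.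

**Step 8.**
- What may go wrong: stalling after the first substitution, because the new alkoxy donor deactivates the ring and C5 is hindered by the peri carbonyl; addition of alkoxide at C2 with opening of the pyranone.
- Fallback: this changes the second oxygen nucleophile to a small hydroxide surrogate. It sets out from 13. One equivalent of sodium 4-methoxybenzyl oxide at low temperature is expected to replace the para fluoride first and give 2-{4-(benzyloxy)-3-[(4-methoxybenzyl)oxy]phenyl}-5-fluoro-3,7-bis[(4-methoxybenzyl)oxy]-4H-chromen-4-one F4. Treatment with 2-(methylsulfonyl)ethanol and NaH in DMF displaces the C5 fluoride to give the transient ether 2-{4-(benzyloxy)-3-[(4-methoxybenzyl)oxy]phenyl}-3,7-bis[(4-methoxybenzyl)oxy]-5-[2-(methylsulfonyl)ethoxy]-4H-chromen-4-one F5. This eliminates methyl vinyl sulfone in the flask to leave the chelated phenol 2-{4-(benzyloxy)-3-[(4-methoxybenzyl)oxy]phenyl}-5-hydroxy-3,7-bis[(4-methoxybenzyl)oxy]-4H-chromen-4-one F6. TFA with anisole then removes the three PMB groups and the fallback rejoins the route at 15.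

**Step 10.**
- What may go wrong: incomplete sulfation at the enolic 3-hydroxyl or at the 3'-hydroxyl next to the benzyloxy group, or partial sulfation of the 5-hydroxyl, giving a mixture of anionic products that is hard to separate.
- Fallback: this introduces the sulfates as neutral, chromatographable diesters. It sets out from 15. Reaction with 2,2,2-trichloroethyl chlorosulfate, Et3N and 4-(dimethylamino)pyridine in THF gives 4'-O-benzylquercetin 3,3',7-tris(2,2,2-trichloroethyl sulfate) F7, which is purified on silica. Zinc dust and HCO2NH4 in methanol then fragment the trichloroethyl groups reductively and free the three sulfate monoesters. The fallback rejoins the route at 16, obtained as its ammonium salt, and step 11 follows as planned.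

**Step 3.**
- What may go wrong: poor regioselectivity of the mono-benzylation, with 3-O-benzyl and dibenzyl ethers formed beside 8.
- Fallback: this reverses the order of alkylation and uses the nucleophilicity of the dianion instead of the acidity of the monoanion. It sets out from 7. Two equivalents of NaH in DMF form the dianion, whose 3-phenoxide is not conjugated with the ester and is the more nucleophilic; one equivalent of 4-methoxybenzyl chloride gives methyl 4-hydroxy-3-[(4-methoxybenzyl)oxy]benzoate F8. Benzylation of the remaining 4-hydroxyl (BnBr, K2CO3, DMF) rejoins the route at 9.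

## Further compounds

F1 | step 7 | {4-(benzyloxy)-3-[(4-methoxybenzyl)oxy]phenyl}methanol | OCc1ccc(OCc2ccccc2)c(OCc2ccc(OC)cc2)c1
F2 | step 7 | 4-(benzyloxy)-3-[(4-methoxybenzyl)oxy]benzaldehyde | O=Cc1ccc(OCc2ccccc2)c(OCc2ccc(OC)cc2)c1
F3 | step 7 | 3-{4-(benzyloxy)-3-[(4-methoxybenzyl)oxy]phenyl}-3-hydroxy-2-[(4-methoxybenzyl)oxy]-1-(2,4,6-trifluorophenyl)propan-1-one (mixture of diastereomers, racemic) | O=C(C(OCc1ccc(OC)cc1)C(O)c1ccc(OCc2ccccc2)c(OCc2ccc(OC)cc2)c1)c1c(F)cc(F)cc1F
F4 | step 8 | 2-{4-(benzyloxy)-3-[(4-methoxybenzyl)oxy]phenyl}-5-fluoro-3,7-bis[(4-methoxybenzyl)oxy]-4H-chromen-4-one | O=c1c(OCc2ccc(OC)cc2)c(-c2ccc(OCc3ccccc3)c(OCc3ccc(OC)cc3)c2)oc2cc(OCc3ccc(OC)cc3)cc(F)c12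
F5 | step 8 | 2-{4-(benzyloxy)-3-[(4-methoxybenzyl)oxy]phenyl}-3,7-bis[(4-methoxybenzyl)oxy]-5-[2-(methylsulfonyl)ethoxy]-4H-chromen-4-one | O=c1c(OCc2ccc(OC)cc2)c(-c2ccc(OCc3ccccc3)c(OCc3ccc(OC)cc3)c2)oc2cc(OCc3ccc(OC)cc3)cc(OCCS(C)(=O)=O)c12
F6 | step 8 | 2-{4-(benzyloxy)-3-[(4-methoxybenzyl)oxy]phenyl}-5-hydroxy-3,7-bis[(4-methoxybenzyl)oxy]-4H-chromen-4-one | O=c1c(OCc2ccc(OC)cc2)c(-c2ccc(OCc3ccccc3)c(OCc3ccc(OC)cc3)c2)oc2cc(OCc3ccc(OC)cc3)cc(O)c12
F7 | step 10 | 4'-O-benzylquercetin 3,3',7-tris(2,2,2-trichloroethyl sulfate) | O=c1c(OS(=O)(=O)OCC(Cl)(Cl)Cl)c(-c2ccc(OCc3ccccc3)c(OS(=O)(=O)OCC(Cl)(Cl)Cl)c2)oc2cc(OS(=O)(=O)OCC(Cl)(Cl)Cl)cc(O)c12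
F8 | step 3 | methyl 4-hydroxy-3-[(4-methoxybenzyl)oxy]benzoate | COC(=O)c1ccc(O)c(OCc2ccc(OC)cc2)c1
A1 | alternative 1 | 2-[4-(benzyloxy)-3-hydroxyphenyl]-3,5,7-trihydroxy-4H-chromen-4-one (4'-O-benzylquercetin) | O=c1c(O)c(-c2ccc(OCc3ccccc3)c(O)c2)oc2cc(O)cc(O)c12
A2 | alternative 1 | 2-(methoxymethoxy)-1-[2,4,6-tris(methoxymethoxy)phenyl]ethan-1-one | COCOCC(=O)c1c(OCOC)cc(OCOC)cc1OCOC
A3 | alternative 1 | 1-(benzyloxy)-4-bromo-2-(methoxymethoxy)benzene | COCOc1cc(Br)ccc1OCc1ccccc1
A4 | alternative 1 | carbon monoxide | [C-]#[O+]
A5 | alternative 2 | 2-iodo-3,5-bis(methoxymethoxy)phenol | COCOc1cc(O)c(I)c(OCOC)c1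
A6 | alternative 2 | 1-(benzyloxy)-4-ethynyl-2-(methoxymethoxy)benzene | C#Cc1ccc(OCc2ccccc2)c(OCOC)c1
A7 | alternative 2 | 2-[4-(benzyloxy)-3-(methoxymethoxy)phenyl]-5,7-bis(methoxymethoxy)-4H-chromen-4-one | O=c1cc(-c2ccc(OCc3ccccc3)c(OCOC)c2)oc2cc(OCOC)cc(OCOC)c12
A8 | alternative 3 | phloroglucinol (benzene-1,3,5-triol) | Oc1cc(O)cc(O)c1
A9 | alternative 3 | ethyl 3-[4-(benzyloxy)-3-(pivaloyloxy)phenyl]-3-oxo-2-(pivaloyloxy)propanoate (racemic) | CCOC(=O)C(OC(=O)C(C)(C)C)C(=O)c1ccc(OCc2ccccc2)c(OC(=O)C(C)(C)C)c1
A10 | alternative 3 | 3,3'-di-O-pivaloyl-4'-O-benzylquercetin | CC(C)(C)C(=O)Oc1c(-c2ccc(OCc3ccccc3)c(OC(=O)C(C)(C)C)c2)oc2cc(O)cc(O)c2c1=O
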